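**Plan**

- Retrosynthesis: cut the C6–O ester bond (trienoic acid from sorbaldehyde), the C8–C12 bond (formyl carbon brought in as a 1,3-dioxolane) and the C9–OH bond. This leaves a 6-oxo-trans-decalin C11 ester, carried as the tert-butyl ester so that acid frees it at the end.
- In that decalin the junction bond C5–C10 is the transannular bond of a ten-membered carbocycle C1–C10 in which C6 is a ketone and C10 is the β-carbon of the C9 ester. Cutting C5–C10 and C3–C4 and rejoining C1–C6 gives a cis-4-isobutenyl-3-vinylcyclohexenol ester.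
- Forward: ring B, C15 and C11 come from tert-butyl Hagemann's ester; C5 (hydroxymethyl, later Wittig to isobutenyl) and the vinyl group are set around an epoxy alcohol. The oxy-Cope shift opens the six-membered ring to the ten-membered ring, and the transannular Michael addition closes rings A and B together.
- Stereochemistry: Sharpless epoxidation fixes the carbinol carbon, and anti opening by the vinyl nucleophile gives the cis-dialkenyl relation. These relay to C10 in the cascade; C5 follows by enolate equilibration, C6 by Luche reduction from the α face, and C9 by enolate hydroxylation anti to the C10 methyl group.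

Key step: step 8

Assumption: ring atoms are discussed with drimane numbers (C1–C10, C11 = carboxyl carbon on C9, C12 = formyl carbon on C8, C15 = methyl on C10), and the trans-fused (5α-H) 6-oxodecalin is taken to be the thermodynamic C5 epimer, as in 6-oxodrimanes.

**Route**

Step 1
Reactants: 1 tert-butyl acetoacetate; 2 methyl vinyl ketone
Product: 4 tert-butyl 2-methyl-4-oxocyclohex-2-ene-1-carboxylate (Hagemann's tert-butyl ester, racemic), via tert-butyl 2-acetyl-5-oxohexanoate 3 (not isolated)
Conditions: t-BuOK (5 mol%), t-BuOH, 0 °C → rt; then pyrrolidine, AcOH, PhMe, reflux (−H2O)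
Reagents that add atoms: none
Why: Michael addition followed by intramolecular aldol condensation (Robinson-type annulation) builds the ring with C15 and C11 in place; the single stereocentre is racemic and is erased in step 2.

Step 2
Reactants: 4 tert-butyl 2-methyl-4-oxocyclohex-2-ene-1-carboxylate
Product: 6 tert-butyl 2-methyl-4-{[(trifluoromethyl)sulfonyl]oxy}cyclohexa-1,3-diene-1-carboxylate, via sodium dienolate of 4 5 (not isolated)
Conditions: NaH, THF, 0 °C; then PhNTf2, 0 °C → rt
Reagents that add atoms: N-phenylbis(trifluoromethanesulfonimide), O=S(=O)(N(c1ccccc1)S(=O)(=O)C(F)(F)F)C(F)(F)F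
Why: γ-Deprotonation of the vinylogous β-keto ester gives the fully conjugated dienolate, and O-sulfonylation at the ketone oxygen (enol triflate formation) gives an achiral dienyl triflate.

Step 3
Reactants: 6 dienyl triflate; 7 (tributylstannyl)methanol
Product: 8 tert-butyl 4-(hydroxymethyl)-2-methylcyclohexa-1,3-diene-1-carboxylate
Conditions: Pd(PPh3)4 (5 mol%), LiCl, 1,4-dioxane, 80 °C
Reagents that add atoms: none
Why: Stille hydroxymethylation of an enol triflate is established and installs C5 as the hydroxymethyl group of an achiral 2,3-disubstituted allylic alcohol.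

Step 4
Reactants: 8 tert-butyl 4-(hydroxymethyl)-2-methylcyclohexa-1,3-diene-1-carboxylate
Product: 9 tert-butyl (1R,6R)-6-(hydroxymethyl)-2-methyl-7-oxabicyclo[4.1.0]hept-2-ene-3-carboxylate
Conditions: Ti(OiPr)4, D-(−)-diethyl tartrate, t-BuOOH, 4 Å MS, CH2Cl2, −20 °C
Reagents that add atoms: tert-butyl hydroperoxide, CC(C)(C)OO
Why: Sharpless asymmetric epoxidation touches only the allylic-alcohol double bond (the tetrasubstituted enoate bond is electron-poor), and since L-(+)-tartrate gives the (2S,3S) series with E-type allylic alcohols of the same CIP pattern, D-(−)-tartrate should give the 1R,6R epoxide that fixes future C6 and the face for C1.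

Step 5
Reactants: 9 epoxy alcohol; 10 vinylmagnesium bromide
Product: 11 tert-butyl (3S,4S)-3-ethenyl-4-hydroxy-4-(hydroxymethyl)-2-methylcyclohex-1-ene-1-carboxylate
Conditions: 10 (3.5 equiv), CuI (10 mol%), THF, −40 → −20 °C; aq NH4Cl
Reagents that add atoms: none
Why: Copper-catalysed Grignard opening of a 2,3-epoxy alcohol goes to C3 when C2 is fully substituted, here also the allylic carbon (SN2′ attack would have to make a quaternary centre at the enoate carbon), and SN2 inversion puts the vinyl group trans to the tertiary hydroxyl, that is cis to the future isobutenyl group.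

Step 6
Reactants: 11 diol
Product: 12 tert-butyl (3S,4S)-3-ethenyl-4-formyl-4-hydroxy-2-methylcyclohex-1-ene-1-carboxylate
Conditions: TEMPO (10 mol%), PhI(OAc)2, CH2Cl2, rt
Reagents that add atoms: none
Why: TEMPO/PhI(OAc)2 oxidation takes the primary alcohol selectively to the aldehyde; the tertiary alcohol, the alkenes and both stereocentres are untouched (the aldehyde carbon has no α-hydrogen).

Step 7
Reactants: 12 hydroxy aldehyde; 13 isopropyltriphenylphosphonium iodide
Product: 14 tert-butyl (3S,4R)-3-ethenyl-4-hydroxy-2-methyl-4-(2-methylprop-1-en-1-yl)cyclohex-1-ene-1-carboxylate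
Conditions: 13 (2.5 equiv), n-BuLi, THF, 0 °C; then 12, −78 → 0 °C
Reagents that add atoms: none
Why: Wittig olefination with the non-stabilised isopropylidene ylide turns the α-hydroxy aldehyde into the 2-methylprop-1-enyl group at low temperature without touching the tertiary alcohol or the C1 stereocentre.

Step 8
Reactants: 14 cis-dialkenyl cyclohexenol
Product: 18 tert-butyl (1S,4aS,8aS)-5,5,8a-trimethyl-4-oxo-1,2,3,4,4a,5,6,8a-octahydronaphthalene-1-carboxylate, via potassium alkoxide of 14 15 (not isolated), via potassium enolate of the ten-membered trienone 16 (not isolated), via cis-fused bicyclic potassium ester enolate 17 (not isolated)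
Conditions: KH (1.05 equiv), 18-crown-6 (1.1 equiv), THF, 0 °C → rt; then t-BuOH, rt; aq NH4Cl
Reagents that add atoms: none
Why: Proposed new method: potassium alkoxide 15 should undergo a chair anionic oxy-Cope shift that joins C3 to C4 and cuts C1–C6, and the ten-membered enolate 16 then adds through C5 to C10, the β-carbon of the tert-butyl enoate, across the ring; the closest known reactions are the anionic oxy-Cope ring expansion of 1,2-dialkenylcyclohexanols to cyclodec-5-enones and transannular Michael additions of medium-ring enolates, which have not been joined in one cascade on this substrate class. The single transannular bond C5–C10 closes ring A in a 6-exo-trig (enolexo) and ring B in a 6-endo-trig (enolendo) sense, attack at the δ-carbon C2 being excluded because it would give a four-membered ring. C10 is the only centre fixed irreversibly: C5 is delivered to the face of the C9=C10 bond on which the isobutenyl group stood in 14, so that 4R in 14 becomes 8aS (C10), first in the cis-fused enolate 17. C5 and C9 then equilibrate through their enolates (t-BuOK/t-BuOH) to the trans-fused ketone with the equatorial ester. The cascade needs a Z C1=C2 bond, the [3,3] shift ahead of retro-aldol cleavage or C1–H removal, and ring closure ahead of ring inversion; allylic 1,3-strain from the cis-methyl of the isobutenyl group turns the oxido group inward and C7 outward, which forces C10 axial at C1 (Z alkene, E enolate), the breaking C1–C6 bond lies near the nodal plane of the enoate so the ester cannot assist heterolysis, and 16 is formed with C5 already in van der Waals contact with C10.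

Step 9
Reactants: 18 octalone ester
Product: 19 tert-butyl (1S,4aS,8aS)-5,5,8a-trimethyl-4-oxodecahydronaphthalene-1-carboxylate
Conditions: H2 (1 atm), 10% Pd/C, EtOAc, rt
Reagents that add atoms: none
Why: Heterogeneous hydrogenation saturates the only unactivated alkene (C1=C2); the ketone and tert-butyl ester are inert and no stereocentre is affected.

Step 10
Reactants: 19 decalone ester
Product: 20 tert-butyl (1S,4aS,8aS)-5,5,8a-trimethyl-4-oxo-1,4,4a,5,6,7,8,8a-octahydronaphthalene-1-carboxylate
Conditions: IBX, DMSO–PhF, 70 °C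
Reagents that add atoms: none
Why: IBX dehydrogenation of the ketone can only give the C7=C8 enone, because the other α-carbon C5 has no β-hydrogen (C4 and C10 are quaternary).

Step 11
Reactants: 20 enone; 21 1,3-dioxolane
Product: 22 tert-butyl (1S,2R,4aS,8aS)-2-(1,3-dioxolan-2-yl)-5,5,8a-trimethyl-4-oxodecahydronaphthalene-1-carboxylate
Conditions: (n-Bu4N)4W10O32 (2 mol%), 21/MeCN, hν (365 nm), rt
Reagents that add atoms: none
Why: Decatungstate-photocatalysed hydrogen-atom transfer gives the 1,3-dioxolan-2-yl radical, whose Giese addition to the enone β-carbon C8 brings in C12 at the aldehyde oxidation level; attack anti to the C10 methyl group is expected, and the C8 configuration is erased in step 12 in any case.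

Step 12
Reactants: 22 dioxolanyl ketone
Product: 23 tert-butyl (1R,4aS,8aS)-2-(1,3-dioxolan-2-yl)-5,5,8a-trimethyl-4-oxo-1,4,4a,5,6,7,8,8a-octahydronaphthalene-1-carboxylate
Conditions: IBX, DMSO–PhF, 70 °C
Reagents that add atoms: none
Why: A second IBX dehydrogenation re-forms the C7=C8 bond, now carrying the masked formyl group, again with no regiochemical alternative.

Step 13
Reactants: 23 dioxolanyl enone
Product: 24 tert-butyl (1R,4R,4aS,8aS)-2-(1,3-dioxolan-2-yl)-4-hydroxy-5,5,8a-trimethyl-1,4,4a,5,6,7,8,8a-octahydronaphthalene-1-carboxylate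
Conditions: NaBH4, CeCl3·7H2O, MeOH, −78 °C
Reagents that add atoms: none
Why: Luche 1,2-reduction delivers hydride to the enone carbonyl from the α face, the β face being screened by the axial C10 and C4 methyl groups, and so gives the axial 6β-alcohol (4R).

Step 14
Reactants: 24 allylic alcohol
Product: 26 tert-butyl (1S,4R,4aS,8aS)-2-(1,3-dioxolan-2-yl)-1,4-dihydroxy-5,5,8a-trimethyl-1,4,4a,5,6,7,8,8a-octahydronaphthalene-1-carboxylate, via dipotassium alkoxide–ester dienolate of 24 25 (not isolated)
Conditions: KHMDS (2.4 equiv), THF, −78 °C; then 2-(phenylsulfonyl)-3-phenyloxaziridine, −78 °C; aq NH4Cl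
Reagents that add atoms: 2-(phenylsulfonyl)-3-phenyloxaziridine, O=S(=O)(N1OC1c1ccccc1)c1ccccc1
Why: Davis enolate hydroxylation: the ester dienolate takes oxygen at its α-carbon C9 from the α face, anti to the adjacent axial C10 methyl group, giving the 9α-alcohol (1S), while the C6 alkoxide is too poor a leaving group for vinylogous elimination.

Step 15
Reactants: 27 sorbaldehyde ((2E,4E)-hexa-2,4-dienal); 28 malonic acid
Product: 29 (2E,4E,6E)-octa-2,4,6-trienoic acid
Conditions: pyridine, piperidine (cat.), 90 °C
Reagents that add atoms: none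
Why: Knoevenagel–Doebner condensation with decarboxylation gives the E α,β-unsaturated acid and leaves the existing E,E-diene unchanged.

Step 16
Reactants: 26 diol; 29 (2E,4E,6E)-octa-2,4,6-trienoic acid
Product: 31 tert-butyl (1S,4R,4aS,8aS)-2-(1,3-dioxolan-2-yl)-1-hydroxy-5,5,8a-trimethyl-4-[(2E,4E,6E)-octa-2,4,6-trienoyloxy]-1,4,4a,5,6,7,8,8a-octahydronaphthalene-1-carboxylate, via (2E,4E,6E)-octa-2,4,6-trienoic 2,4,6-trichlorobenzoic anhydride 30 (not isolated)
Conditions: 29, 2,4,6-trichlorobenzoyl chloride, Et3N, THF, rt; then 26, DMAP, PhMe, rt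
Reagents that add atoms: none
Why: Yamaguchi esterification through the mixed anhydride acylates the secondary allylic 6β-hydroxyl under DMAP catalysis, while the tertiary C9 hydroxyl is too hindered to react.

Step 17
Reactants: 31 protected ester
Product: 33 ustusoic acid B, (1S,4R,4aS,8aS)-2-formyl-1-hydroxy-5,5,8a-trimethyl-4-[(2E,4E,6E)-octa-2,4,6-trienoyloxy]-1,4,4a,5,6,7,8,8a-octahydronaphthalene-1-carboxylic acid, via tert-butyl ester aldehyde 32 (not isolated)
Conditions: TFA–CH2Cl2–H2O (10:10:1), 0 °C → rt
Reagents that add atoms: water, O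
Why: Acid hydrolysis of the dioxolane (giving the enal) and acidolysis of the tert-butyl ester (loss of 2-methylpropene) occur in one operation; once the enal is present the allylic C6 ester and the C9 carbinol are poor cation precursors, so the trienoate and all stereocentres should survive.

**Compound list**

1 | tert-butyl acetoacetate | CC(=O)CC(=O)OC(C)(C)C | starting material
2 | methyl vinyl ketone | CC(=O)C=C | starting material
3 | tert-butyl 2-acetyl-5-oxohexanoate (racemic) | CC(=O)CCC(C(C)=O)C(=O)OC(C)(C)C | intermediate (not isolated)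
4 | tert-butyl 2-methyl-4-oxocyclohex-2-ene-1-carboxylate (racemic) | CC1=CC(=O)CCC1C(=O)OC(C)(C)C | intermediate
5 | sodium 4-(tert-butoxycarbonyl)-3-methylcyclohexa-1,3-dien-1-olate | [Na+].[O-]C1=CC(C)=C(C(=O)OC(C)(C)C)CC1 | intermediate (not isolated)
6 | tert-butyl 2-methyl-4-{[(trifluoromethyl)sulfonyl]oxy}cyclohexa-1,3-diene-1-carboxylate | CC1=C(C(=O)OC(C)(C)C)CCC(OS(=O)(=O)C(F)(F)F)=C1 | intermediate
7 | (tributylstannyl)methanol | CCCC[Sn](CCCC)(CCCC)CO | starting material
8 | tert-butyl 4-(hydroxymethyl)-2-methylcyclohexa-1,3-diene-1-carboxylate | CC1=C(C(=O)OC(C)(C)C)CCC(CO)=C1 | intermediate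
9 | tert-butyl (1R,6R)-6-(hydroxymethyl)-2-methyl-7-oxabicyclo[4.1.0]hept-2-ene-3-carboxylate | OC[C@]12CCC(C(=O)OC(C)(C)C)=C(C)[C@H]1O2 | intermediate
10 | vinylmagnesium bromide | C=C[Mg]Br | starting material
11 | tert-butyl (3S,4S)-3-ethenyl-4-hydroxy-4-(hydroxymethyl)-2-methylcyclohex-1-ene-1-carboxylate | O[C@]1(CO)[C@@H](C=C)C(C)=C(C(=O)OC(C)(C)C)CC1 | intermediate
12 | tert-butyl (3S,4S)-3-ethenyl-4-formyl-4-hydroxy-2-methylcyclohex-1-ene-1-carboxylate | O[C@]1(C=O)[C@@H](C=C)C(C)=C(C(=O)OC(C)(C)C)CC1 | intermediate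
13 | isopropyltriphenylphosphonium iodide | CC(C)[P+](c1ccccc1)(c1ccccc1)c1ccccc1.[I-] | starting material
14 | tert-butyl (3S,4R)-3-ethenyl-4-hydroxy-2-methyl-4-(2-methylprop-1-en-1-yl)cyclohex-1-ene-1-carboxylate (vinyl and isobutenyl cis) | O[C@]1(C=C(C)C)[C@@H](C=C)C(C)=C(C(=O)OC(C)(C)C)CC1 | intermediate (key-step precursor)
15 | potassium alkoxide of 14 | [K+].[O-][C@]1(C=C(C)C)[C@@H](C=C)C(C)=C(C(=O)OC(C)(C)C)CC1 | intermediate (not isolated)
16 | potassium enolate (C5=C6, ring carbons C4 and C7 trans) of tert-butyl 4,4,10-trimethyl-6-oxocyclodeca-1,9-diene-9-carboxylate (ring numbered as in the drimane; C1=C2 cis; C9=C10 with ring carbons cis) | [K+].[O-]/C1=C\C(C)(C)C/C=C\C(C)=C(C(=O)OC(C)(C)C)/CC1 | intermediate (not isolated)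
17 | potassium ester enolate (C9=C11) of the cis-fused (4aR,8aS) bicyclic keto ester | [K+].O=C1CCC(=C([O-])OC(C)(C)C)[C@@]2(C)C=CCC(C)(C)[C@@H]12 | intermediate (not isolated)
18 | tert-butyl (1S,4aS,8aS)-5,5,8a-trimethyl-4-oxo-1,2,3,4,4a,5,6,8a-octahydronaphthalene-1-carboxylate | O=C1CC[C@H](C(=O)OC(C)(C)C)[C@@]2(C)C=CCC(C)(C)[C@H]12 | intermediate (key-step product)
19 | tert-butyl (1S,4aS,8aS)-5,5,8a-trimethyl-4-oxodecahydronaphthalene-1-carboxylate | O=C1CC[C@H](C(=O)OC(C)(C)C)[C@@]2(C)CCCC(C)(C)[C@H]12 | intermediate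
20 | tert-butyl (1S,4aS,8aS)-5,5,8a-trimethyl-4-oxo-1,4,4a,5,6,7,8,8a-octahydronaphthalene-1-carboxylate | O=C1C=C[C@H](C(=O)OC(C)(C)C)[C@@]2(C)CCCC(C)(C)[C@H]12 | intermediate
21 | 1,3-dioxolane | C1COCO1 | starting material
22 | tert-butyl (1S,2R,4aS,8aS)-2-(1,3-dioxolan-2-yl)-5,5,8a-trimethyl-4-oxodecahydronaphthalene-1-carboxylate (expected major C8 epimer) | O=C1C[C@@H](C2OCCO2)[C@H](C(=O)OC(C)(C)C)[C@@]3(C)CCCC(C)(C)[C@H]13 | intermediate
23 | tert-butyl (1R,4aS,8aS)-2-(1,3-dioxolan-2-yl)-5,5,8a-trimethyl-4-oxo-1,4,4a,5,6,7,8,8a-octahydronaphthalene-1-carboxylate | O=C1C=C(C2OCCO2)[C@H](C(=O)OC(C)(C)C)[C@@]3(C)CCCC(C)(C)[C@H]13 | intermediate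
24 | tert-butyl (1R,4R,4aS,8aS)-2-(1,3-dioxolan-2-yl)-4-hydroxy-5,5,8a-trimethyl-1,4,4a,5,6,7,8,8a-octahydronaphthalene-1-carboxylate | O[C@@H]1C=C(C2OCCO2)[C@H](C(=O)OC(C)(C)C)[C@@]3(C)CCCC(C)(C)[C@H]13 | intermediate
25 | dipotassium salt of 24 (C6 alkoxide, C9=C11 ester enolate) | [K+].[K+].[O-][C@@H]1C=C(C2OCCO2)C(=C([O-])OC(C)(C)C)[C@@]3(C)CCCC(C)(C)[C@H]13 | intermediate (not isolated)
26 | tert-butyl (1S,4R,4aS,8aS)-2-(1,3-dioxolan-2-yl)-1,4-dihydroxy-5,5,8a-trimethyl-1,4,4a,5,6,7,8,8a-octahydronaphthalene-1-carboxylate | O[C@@H]1C=C(C2OCCO2)[C@](O)(C(=O)OC(C)(C)C)[C@@]3(C)CCCC(C)(C)[C@H]13 | intermediate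
27 | sorbaldehyde, (2E,4E)-hexa-2,4-dienal | C/C=C/C=C/C=O | starting material
28 | malonic acid | OC(=O)CC(=O)O | starting material
29 | (2E,4E,6E)-octa-2,4,6-trienoic acid | C/C=C/C=C/C=C/C(=O)O | intermediate
30 | (2E,4E,6E)-octa-2,4,6-trienoic 2,4,6-trichlorobenzoic anhydride | C/C=C/C=C/C=C/C(=O)OC(=O)c1c(Cl)cc(Cl)cc1Cl | intermediate (not isolated)
31 | tert-butyl (1S,4R,4aS,8aS)-2-(1,3-dioxolan-2-yl)-1-hydroxy-5,5,8a-trimethyl-4-[(2E,4E,6E)-octa-2,4,6-trienoyloxy]-1,4,4a,5,6,7,8,8a-octahydronaphthalene-1-carboxylate | C/C=C/C=C/C=C/C(=O)O[C@@H]1C=C(C2OCCO2)[C@](O)(C(=O)OC(C)(C)C)[C@@]3(C)CCCC(C)(C)[C@H]13 | intermediate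
32 | tert-butyl (1S,4R,4aS,8aS)-2-formyl-1-hydroxy-5,5,8a-trimethyl-4-[(2E,4E,6E)-octa-2,4,6-trienoyloxy]-1,4,4a,5,6,7,8,8a-octahydronaphthalene-1-carboxylate | C/C=C/C=C/C=C/C(=O)O[C@@H]1C=C(C=O)[C@](O)(C(=O)OC(C)(C)C)[C@@]2(C)CCCC(C)(C)[C@H]12 | intermediate (not isolated)
33 | ustusoic acid B | C/C=C/C=C/C=C/C(=O)O[C@@H]1C=C(C=O)[C@](O)(C(=O)O)[C@@]2(C)CCCC(C)(C)[C@H]12 | target

**Count and risks**

Total: 17 steps. Longest linear sequence: 16 steps (steps 1–14, 16, 17); step 15 is a one-step side branch.

Steps most likely to fail: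

1. Step 8 (proposed new method). The alkoxide may fragment by retro-vinylogous aldol cleavage or lose the C1 proton. The ring enolate may also be scrambled by proton transfer, or the ring may invert, before C5 reaches C10; yield and the relay of configuration to C10 would then erode. Fallback from 14 back to 18, splitting the cascade into two known reactions: run the anionic oxy-Cope rearrangement of 14 at −20 °C (KHMDS, 18-crown-6, THF) and quench the enolate at −78 °C with TMSCl/Et3N to give the trimethylsilyl enol ether of the ten-membered trienone F1. Treating F1 with TiCl4 in CH2Cl2 at −78 °C (transannular Mukaiyama–Michael addition to the enoate) should give, after aqueous work-up, the cis-fused keto ester F2. DBU in toluene then epimerises C5 and returns 18.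

2. Step 5. The vinyl copper reagent may attack in SN2′ fashion at the enoate carbon or reduce the vinyl epoxide by electron transfer instead of opening it at C1 (regiochemical leakage). Fallback from 9 back to 11, using hydroxyl-directed alane delivery: open 9 with diethyl[(trimethylsilyl)ethynyl]aluminium (from trimethylsilylacetylene, n-BuLi and Et2AlCl; toluene, 0 °C), which attacks C3 of 2,3-epoxy alcohols with inversion, to give the silylalkynyl diol F3. Buffered TBAF/AcOH removes silicon to give the ethynyl diol F4, and Lindlar semi-hydrogenation (Pd/CaCO3/Pb, quinoline, H2) gives 11.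

3. Step 14. Deprotonation of the hindered C9–H may be slow, and the dienolate may take oxygen at C7 or add to the sulfonimine by-product (loss of regiocontrol in the oxidation). Fallback from 23 back to 26, hydroxylating before the reduction by a different mechanism: aerobic γ-hydroxylation of the extended enolate of 23 (Cs2CO3, P(OEt)3, O2, DMSO, rt; the tertiary hydroperoxide is reduced in situ) should give the 9α-hydroxy enone F5, again from the face anti to the C10 methyl group. Luche reduction (NaBH4, CeCl3·7H2O, MeOH, −78 °C) then gives 26.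

Further compounds
F1 | step 8 | tert-butyl 4,4,10-trimethyl-6-[(trimethylsilyl)oxy]cyclodeca-1,5,9-triene-9-carboxylate (ring numbered as in the drimane; same alkene geometries as 16) | C[Si](C)(C)O/C1=C\C(C)(C)C/C=C\C(C)=C(C(=O)OC(C)(C)C)/CC1
F2 | step 8 | tert-butyl (1S,4aR,8aS)-5,5,8a-trimethyl-4-oxo-1,2,3,4,4a,5,6,8a-octahydronaphthalene-1-carboxylate (cis-fused C5 epimer of 18) | O=C1CC[C@H](C(=O)OC(C)(C)C)[C@@]2(C)C=CCC(C)(C)[C@@H]12
F3 | step 5 | tert-butyl 4-hydroxy-4-(hydroxymethyl)-2-methyl-3-[(trimethylsilyl)ethynyl]cyclohex-1-ene-1-carboxylate (alkynyl trans to the tertiary hydroxyl, same spatial arrangement as 11) | O[C@]1(CO)[C@@H](C#C[Si](C)(C)C)C(C)=C(C(=O)OC(C)(C)C)CC1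
F4 | step 5 | tert-butyl 3-ethynyl-4-hydroxy-4-(hydroxymethyl)-2-methylcyclohex-1-ene-1-carboxylate (same spatial arrangement as 11) | O[C@]1(CO)[C@@H](C#C)C(C)=C(C(=O)OC(C)(C)C)CC1
F5 | step 14 | tert-butyl (1S,4aS,8aS)-2-(1,3-dioxolan-2-yl)-1-hydroxy-5,5,8a-trimethyl-4-oxo-1,4,4a,5,6,7,8,8a-octahydronaphthalene-1-carboxylate | O=C1C=C(C2OCCO2)[C@](O)(C(=O)OC(C)(C)C)[C@@]3(C)CCCC(C)(C)[C@H]13
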